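**Plan**

1. Locants (elemane numbering): ring C5–C6–C7–C8–C9–C10; C10 bears CH3 and the vinyl group C1=C2, C5 bears C4(=C3H2)–C15H2OH, C6 bears OH, C7 bears C11(=C13H2)–C12O2H, C8 bears the ester oxygen.
2. Retrosynthesis cuts, in order: (a) the C8–O acyl bond, the C12 oxidation level (CO2H back to CH3) and the silyl ethers; (b) C7–C8 (retro carbonyl-ene) and C9–C10 (retro-Claisen) together, which opens the cyclohexane to an acyclic allyl vinyl ether; (c) C5–C6 (allylboration of 3-methylbut-2-enal); (d) C5–C10 and C3–C4 (carbocupration of a propiolate, boron trapping).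
3. Enabling feature: quaternary C10 with its vinyl group and the C9H2–C8 carbinol unit is the γ,δ-unsaturated aldehyde pattern of a Claisen shift; C8–O next to C7 carrying the C11=C13 methylene is the homoallylic alcohol pattern of a carbonyl-ene reaction. One aldehyde carbon (C8) links both events.
4. Forward: three-component assembly of a dienyl allylboronate, asymmetric allylboration (chain complete), protecting-group exchange and O-vinylation; then the only ring (cyclohexane C5–C10) forms in one operation. C8 is reset through the ketone and acylated, C12 is oxidised to the acid, silyl ethers are removed last.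
5. Stereochemistry: C5/C6 from the closed chair of a chiral-phosphoric-acid-catalysed allylboration (Z γ-substituent gives syn; catalyst gives absolute sense); C10 and C7 from the Claisen and ene chairs under control of C5/C6 and the Z C1=C10 geometry; C8 from equatorial hydride delivery; side-chain Z alkene from a Z-selective Horner–Wadsworth–Emmons reaction.

Key step: step 9

Remark: the target is taken as the free C6-hydroxy C12-acid exactly as drawn (a latent γ-lactone), so hydroxyl and acid are unveiled only at the end under buffered, non-acidic conditions. TBS = tert-butyldimethylsilyl, PMB = 4-methoxybenzyl.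

**Route**

Step 1
Reactants: 1 but-2-yn-1-ol
Product: 3 (2Z)-3-iodobut-2-en-1-ol, via cyclic vinylalanate 2 (not isolated)
Conditions: NaAlH2(OCH2CH2OCH3)2, THF, 0 °C → rt; then I2, −78 → 0 °C
Reagents that add atoms: iodine, II
Why: Hydroxyl-directed trans-hydroalumination of the propargylic alcohol puts aluminium on the distal carbon inside a five-membered alanate and iodine replaces it with retention, so the Z vinyl iodide (I cis to CH2OH) results and later becomes the Z C1=C10 alkene.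

Step 2
Reactants: 3 (2Z)-3-iodobut-2-en-1-ol
Product: 4 1-({[(2Z)-3-iodobut-2-en-1-yl]oxy}methyl)-4-methoxybenzene
Conditions: NaH, 4-methoxybenzyl chloride, Bu4NI (cat.), THF/DMF, 0 °C → rt
Reagents that add atoms: 4-methoxybenzyl chloride, COc1ccc(CCl)cc1
Why: Williamson ether synthesis gives a PMB ether that withstands t-BuLi, organocopper, aluminium hydride and silyl triflate and, unlike a silyl ether, cannot migrate to the cis vinyl anion.

Step 3
Reactants: 4 1-({[(2Z)-3-iodobut-2-en-1-yl]oxy}methyl)-4-methoxybenzene; 5 ethyl prop-2-ynoate; 6 2-(iodomethyl)-4,4,5,5-tetramethyl-1,3,2-dioxaborolane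
Product: 10 ethyl (2E,4Z)-6-[(4-methoxybenzyl)oxy]-4-methyl-2-[(4,4,5,5-tetramethyl-1,3,2-dioxaborolan-2-yl)methyl]hexa-2,4-dienoate, via alkenyllithium 7 (not isolated), via alkenylcopper 8 (not isolated), via cuprio dienoate 9 (not isolated)
Conditions: t-BuLi (2 equiv), Et2O, −78 °C; CuBr·SMe2, THF, −78 → −50 °C; 5, −78 °C; then HMPA, 6, −78 → 0 °C
Reagents that add atoms: none
Why: Iodine–lithium exchange and transmetalation keep the alkene geometry, syn-carbocupration of the propiolate forms C5–C10 with the new alkenyl group cis to copper, and alkylation of the α-cuprio ester with the iodomethylboronate forms C3–C4 with retention, a known one-pot route to 2-alkoxycarbonyl allylboronates.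

Step 4
Reactants: 10 ethyl (2E,4Z)-6-[(4-methoxybenzyl)oxy]-4-methyl-2-[(4,4,5,5-tetramethyl-1,3,2-dioxaborolan-2-yl)methyl]hexa-2,4-dienoate; 11 3-methylbut-2-enal
Product: 13 ethyl (3S,4Z)-3-[(1S)-1-hydroxy-3-methylbut-2-en-1-yl]-6-[(4-methoxybenzyl)oxy]-4-methyl-2-methylidenehex-4-enoate, via borate ester 12 (not isolated)
Conditions: (R)-3,3′-bis(2,4,6-triisopropylphenyl)-1,1′-binaphthyl-2,2′-diyl hydrogen phosphate (10 mol %), 4 Å molecular sieves, toluene, 0 °C → rt; aqueous NaHCO3 work-up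
Reagents that add atoms: none
Why: Brønsted-acid-catalysed allylboration through a closed six-membered chair forms C5–C6 with the C10 branch (cis to CH2B) axial and the aldehyde residue equatorial (syn relation of C5 and C6), and the (R)-phosphoric acid should direct the allyl unit to the re face of the aldehyde as it does for simple allyl and crotyl pinacol boronates, giving (3S,1′S)-13; any lactone formed by cyclisation of 13 converges on 14 in step 5.

Step 5
Reactants: 13 ethyl (3S,4Z)-3-[(1S)-1-hydroxy-3-methylbut-2-en-1-yl]-6-[(4-methoxybenzyl)oxy]-4-methyl-2-methylidenehex-4-enoate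
Product: 14 (3S,4Z)-3-[(1S)-1-hydroxy-3-methylbut-2-en-1-yl]-6-[(4-methoxybenzyl)oxy]-4-methyl-2-methylidenehex-4-en-1-ol
Conditions: i-Bu2AlH (4 equiv), CH2Cl2, −78 → 0 °C; aqueous KNaC4H4O6 work-up
Reagents that add atoms: none
Why: 1,2-Reduction of the α-substituted acrylate by the aluminium hydride gives the 2-methylidene-1,4-diol (C15 and C6 oxygens) without touching the stereocentres or the skipped diene.

Step 6
Reactants: 14 (3S,4Z)-3-[(1S)-1-hydroxy-3-methylbut-2-en-1-yl]-6-[(4-methoxybenzyl)oxy]-4-methyl-2-methylidenehex-4-en-1-ol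
Product: 15 bis-TBS ether of 14 [(3S,4Z)-1-(TBS-oxy)-3-[(1S)-1-(TBS-oxy)-3-methylbut-2-en-1-yl]-6-(PMB-oxy)-4-methyl-2-methylidenehex-4-ene]
Conditions: t-BuMe2SiOTf, 2,6-lutidine, CH2Cl2, −78 → 0 °C
Reagents that add atoms: tert-butyldimethylsilyl trifluoromethanesulfonate, CC(C)(C)[Si](C)(C)OS(=O)(=O)C(F)(F)F
Why: Silylation with the silyl triflate and a hindered pyridine covers the primary and the hindered secondary allylic hydroxyl alike and makes the C6 branch the bulkiest group on C5.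

Step 7
Reactants: 15 bis-TBS ether of 14
Product: 16 (2Z,4S)-6-(TBS-oxy)-4-[(1S)-1-(TBS-oxy)-3-methylbut-2-en-1-yl]-3-methyl-5-methylidenehex-2-en-1-ol
Conditions: 2,3-dichloro-5,6-dicyano-1,4-benzoquinone, CH2Cl2/pH 7 phosphate buffer, 0 °C
Reagents that add atoms: none
Why: Oxidative cleavage of the electron-rich benzyl ether through its charge-transfer complex with the quinone frees only the C2 hydroxyl, the silyl ethers being stable under buffered conditions.

Step 8
Reactants: 16 (2Z,4S)-6-(TBS-oxy)-4-[(1S)-1-(TBS-oxy)-3-methylbut-2-en-1-yl]-3-methyl-5-methylidenehex-2-en-1-ol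
Product: 17 ethenyl ether of 16 [(3S,4Z)-1-(TBS-oxy)-3-[(1S)-1-(TBS-oxy)-3-methylbut-2-en-1-yl]-6-(ethenyloxy)-4-methyl-2-methylidenehex-4-ene]
Conditions: butyl vinyl ether (solvent), Pd(OCOCF3)2 (2 mol %), 4,7-diphenyl-1,10-phenanthroline (2 mol %), Et3N (cat.), 75 °C
Reagents that add atoms: butyl vinyl ether, C=COCCCC
Why: Palladium-catalysed transfer vinylation (trans-etherification with an alkyl vinyl ether) of the primary allylic alcohol gives the allyl vinyl ether well below the temperature of its [3,3] shift.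

Step 9
Reactants: 17 ethenyl ether of 16
Product: 19 (1S,2R,3R,4S,5S)-3-(TBS-oxy)-4-[3-(TBS-oxy)prop-1-en-2-yl]-5-ethenyl-5-methyl-2-(prop-1-en-2-yl)cyclohexan-1-ol, via aldehyde 18 (not isolated)
Conditions: toluene (0.02 M), 140 °C, sealed base-washed tube; then cool to −78 °C, Me2AlCl (1.5 equiv), −78 → −20 °C, same flask
Reagents that add atoms: none
Why: Heating 17 triggers a concerted suprafacial [3,3] (Claisen) shift through a chair that forms C9–C10, breaks C2–O and unveils the C10 vinyl group together with aldehyde 18; on cooling, Me2AlCl activates this aldehyde for an intramolecular carbonyl-ene reaction in which C7 of the 2-methylprop-1-enyl group bonds to C8 while an allylic CH3 hydrogen passes to oxygen, which forms C7–C8 and the C11=C13 methylene. The closest known reaction types are the tandem Claisen–ene sequence of allyl vinyl ethers and the citronellal-to-isopulegol cyclisation. The only ring, the cyclohexane C5–C10, closes in a 6-exo-trig mode with respect to both the C7=C11 alkene and the C8=O group, helped by the Thorpe–Ingold effect of quaternary C10. C10 (S) is set in the Claisen chair: the Z alkene places the C5 branch axial with C5–H turned inside (allylic 1,3-strain against C2), so C9 bonds on the face next to the flat C4 propenyl unit and anti to the bulky C6 silyloxy-alkenyl branch; C7 is set in the ene chair, where C10–CH3 and the C4 branch on C5 are trans-diaxial and C6–OTBS, the vinyl group and the reacting alkene are equatorial (an axial alkene would be syn-axial to the C4 branch); C8 forms mainly with oxygen equatorial (an axial C=O would be syn-axial to C10–CH3) and is reset in steps 10 and 11. The step needs face selectivity at C10 and chemoselectivity for the trisubstituted alkene over the 1,1-disubstituted C3=C4 alkene; the first rests on the A(1,3)-locked conformation, the second on the higher nucleophilicity of the trisubstituted alkene, which alone offers an allylic methyl hydrogen, and 140 °C is low enough to keep the Cope shift of the 1,5-diene C2=C1–C10–C5–C4=C3 slow.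

Step 10
Reactants: 19 (1S,2R,3R,4S,5S)-3-(TBS-oxy)-4-[3-(TBS-oxy)prop-1-en-2-yl]-5-ethenyl-5-methyl-2-(prop-1-en-2-yl)cyclohexan-1-ol
Product: 20 (2S,3R,4S,5S)-3-(TBS-oxy)-4-[3-(TBS-oxy)prop-1-en-2-yl]-5-ethenyl-5-methyl-2-(prop-1-en-2-yl)cyclohexan-1-one
Conditions: Dess–Martin periodinane, CH2Cl2, 0 °C → rt
Reagents that add atoms: none
Why: Dess–Martin oxidation converts the C8 alcohol (either epimer) into one ketone under non-basic conditions that leave the β,γ-unsaturated, β-silyloxy ketone unenolised.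

Step 11
Reactants: 20 (2S,3R,4S,5S)-3-(TBS-oxy)-4-[3-(TBS-oxy)prop-1-en-2-yl]-5-ethenyl-5-methyl-2-(prop-1-en-2-yl)cyclohexan-1-one
Product: 21 (1R,2R,3R,4S,5S)-3-(TBS-oxy)-4-[3-(TBS-oxy)prop-1-en-2-yl]-5-ethenyl-5-methyl-2-(prop-1-en-2-yl)cyclohexan-1-ol
Conditions: LiBH(s-Bu)3, THF, −78 °C; H2O quench
Reagents that add atoms: none
Why: The bulky borohydride attacks C8 from the equatorial direction because the axial face is shielded by the syn-axial C10 methyl group, which gives the axial (8R) alcohol of the target (steric-approach-controlled reduction of a hindered cyclohexanone).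

Step 12
Reactants: 22 diphenyl phosphite; 23 tert-butyl 2-bromopropanoate
Product: 24 tert-butyl 2-(diphenoxyphosphoryl)propanoate
Conditions: NaH, THF, 0 °C → rt
Reagents that add atoms: none
Why: Michaelis–Becker alkylation of the sodium salt of the H-phosphonate with the α-bromo ester gives the diaryl phosphonate needed for a Z-selective olefination.

Step 13
Reactants: 24 tert-butyl 2-(diphenoxyphosphoryl)propanoate; 25 2-oxoethyl acetate
Product: 26 tert-butyl (2Z)-4-(acetyloxy)-2-methylbut-2-enoate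
Conditions: NaH, THF, 0 °C; then 25, −78 → 0 °C
Reagents that add atoms: none
Why: Horner–Wadsworth–Emmons olefination with an electron-poor diaryl phosphonate collapses fast through the syn oxaphosphetane and should give the Z trisubstituted enoate (ester cis to CH2OAc) with the acetate already in place, so that no free γ-hydroxy enoate able to lactonise ever appears.

Step 14
Reactants: 26 tert-butyl (2Z)-4-(acetyloxy)-2-methylbut-2-enoate
Product: 27 (2Z)-4-(acetyloxy)-2-methylbut-2-enoic acid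
Conditions: CF3CO2H/CH2Cl2 (1:4), 0 °C → rt
Reagents that add atoms: none
Why: Acidolysis of the tert-butyl ester with loss of isobutene frees the acid and leaves the acetate and the Z alkene intact.

Step 15
Reactants: 21 (1R,2R,3R,4S,5S)-3-(TBS-oxy)-4-[3-(TBS-oxy)prop-1-en-2-yl]-5-ethenyl-5-methyl-2-(prop-1-en-2-yl)cyclohexan-1-ol; 27 (2Z)-4-(acetyloxy)-2-methylbut-2-enoic acid
Product: 29 (1R,2R,3R,4S,5S)-3-(TBS-oxy)-4-[3-(TBS-oxy)prop-1-en-2-yl]-5-ethenyl-5-methyl-2-(prop-1-en-2-yl)cyclohexyl (2Z)-4-(acetyloxy)-2-methylbut-2-enoate, via mixed anhydride 28 (not isolated)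
Conditions: 27, 2,4,6-trichlorobenzoyl chloride, Et3N, toluene, rt; then 21, 4-(dimethylamino)pyridine (cat.), toluene, 60 °C
Reagents that add atoms: none
Why: Yamaguchi esterification, in which the hindered axial C8 alcohol attacks the less hindered carbonyl of the mixed anhydride, is the established way to acylate hindered alcohols with angelate-type Z acids without Z-to-E isomerisation.

Step 16
Reactants: 29 (1R,2R,3R,4S,5S)-3-(TBS-oxy)-4-[3-(TBS-oxy)prop-1-en-2-yl]-5-ethenyl-5-methyl-2-(prop-1-en-2-yl)cyclohexyl (2Z)-4-(acetyloxy)-2-methylbut-2-enoate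
Product: 30 (1R,2R,3R,4S,5S)-3-(TBS-oxy)-4-[3-(TBS-oxy)prop-1-en-2-yl]-5-ethenyl-2-(3-hydroxyprop-1-en-2-yl)-5-methylcyclohexyl (2Z)-4-(acetyloxy)-2-methylbut-2-enoate
Conditions: SeO2 (0.3 equiv), t-BuOOH (3 equiv), CH2Cl2, 0 °C → rt
Reagents that add atoms: tert-butyl hydroperoxide, CC(C)(C)OO
Why: Selenium dioxide allylic oxidation (ene reaction at the C11=C13 methylene, then [2,3] shift) hydroxylates the C12 methyl group, the C3=C4 alkene being deactivated by its allylic silyloxy group and lacking a methyl hydrogen, the vinyl group having no allylic hydrogen and the enoate being electron-poor.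

Step 17
Reactants: 30 (1R,2R,3R,4S,5S)-3-(TBS-oxy)-4-[3-(TBS-oxy)prop-1-en-2-yl]-5-ethenyl-2-(3-hydroxyprop-1-en-2-yl)-5-methylcyclohexyl (2Z)-4-(acetyloxy)-2-methylbut-2-enoate
Product: 32 2-[(1R,2R,3S,4S,6R)-6-{[(2Z)-4-(acetyloxy)-2-methylbut-2-enoyl]oxy}-2-(TBS-oxy)-3-[3-(TBS-oxy)prop-1-en-2-yl]-4-ethenyl-4-methylcyclohexyl]prop-2-enoic acid, via enal 31 (not isolated)
Conditions: (2,2,6,6-tetramethylpiperidin-1-yl)oxyl (cat.), PhI(OAc)2, CH2Cl2, rt; then t-BuOH/H2O, 2-methylbut-2-ene, NaH2PO4, NaClO2, 0 °C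
Reagents that add atoms: sodium chlorite, [Na+].[O-]Cl=O
Why: Oxoammonium oxidation of the primary allylic alcohol to the α-methylene aldehyde followed by Pinnick chlorite oxidation, with an alkene scavenger for hypochlorite, gives the acrylic acid without touching the other alkenes.

Step 18
Reactants: 32 2-[(1R,2R,3S,4S,6R)-6-{[(2Z)-4-(acetyloxy)-2-methylbut-2-enoyl]oxy}-2-(TBS-oxy)-3-[3-(TBS-oxy)prop-1-en-2-yl]-4-ethenyl-4-methylcyclohexyl]prop-2-enoic acid
Product: 33 2-[(1S,2R,3S,4S,6R)-6-{[(2Z)-4-(acetyloxy)-2-methylbut-2-enoyl]oxy}-4-ethenyl-2-hydroxy-3-(3-hydroxyprop-1-en-2-yl)-4-methylcyclohexyl]prop-2-enoic acid (CNP0261293.2)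
Conditions: Bu4NF, AcOH (1:1), THF, 0 °C → rt; work-up with pH 5–6 buffer at 0 °C
Reagents that add atoms: none
Why: Buffered fluoride desilylation removes both TBS groups while the acid stays largely as its carboxylate, which should keep the freed C6 hydroxyl from lactonising onto C12 and spare the acetate and the enoate ester.

**Compound list**

1 | but-2-yn-1-ol | CC#CCO | starting material
2 | sodium 2,2-bis(2-methoxyethoxy)-3-methyl-2,5-dihydro-1,2-oxaluminol-2-uide (cyclic vinylalanate) | CC1=CCO[Al-]1(OCCOC)OCCOC.[Na+] | intermediate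
3 | (2Z)-3-iodobut-2-en-1-ol | OC/C=C(/C)I | intermediate
4 | 1-({[(2Z)-3-iodobut-2-en-1-yl]oxy}methyl)-4-methoxybenzene | COc1ccc(COC/C=C(/C)I)cc1 | intermediate
5 | ethyl prop-2-ynoate | C#CC(=O)OCC | starting material
6 | 2-(iodomethyl)-4,4,5,5-tetramethyl-1,3,2-dioxaborolane | ICB1OC(C)(C)C(C)(C)O1 | starting material
7 | alkenyllithium from 4 (Li in place of I, Li cis to CH2OPMB) | COc1ccc(COC/C=C(/C)[Li])cc1 | intermediate
8 | alkenylcopper from 7 (Cu cis to CH2OPMB) | COc1ccc(COC/C=C(/C)[Cu])cc1 | intermediate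
9 | ethyl (2Z,4Z)-2-cuprio-6-[(4-methoxybenzyl)oxy]-4-methylhexa-2,4-dienoate | CCOC(=O)/C([Cu])=C/C(C)=C\COCc1ccc(OC)cc1 | intermediate
10 | ethyl (2E,4Z)-6-[(4-methoxybenzyl)oxy]-4-methyl-2-[(4,4,5,5-tetramethyl-1,3,2-dioxaborolan-2-yl)methyl]hexa-2,4-dienoate | CCOC(=O)/C(CB1OC(C)(C)C(C)(C)O1)=C/C(C)=C\COCc1ccc(OC)cc1 | intermediate
11 | 3-methylbut-2-enal | CC(C)=CC=O | starting material
12 | O-(pinacolatoboryl) derivative of 13 (borate ester, 3S,1′S) | CCOC(=O)C(=C)[C@@H]([C@@H](OB1OC(C)(C)C(C)(C)O1)C=C(C)C)/C(C)=C\COCc1ccc(OC)cc1 | intermediate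
13 | ethyl (3S,4Z)-3-[(1S)-1-hydroxy-3-methylbut-2-en-1-yl]-6-[(4-methoxybenzyl)oxy]-4-methyl-2-methylidenehex-4-enoate | CCOC(=O)C(=C)[C@@H]([C@@H](O)C=C(C)C)/C(C)=C\COCc1ccc(OC)cc1 | intermediate
14 | (3S,4Z)-3-[(1S)-1-hydroxy-3-methylbut-2-en-1-yl]-6-[(4-methoxybenzyl)oxy]-4-methyl-2-methylidenehex-4-en-1-ol | OCC(=C)[C@@H]([C@@H](O)C=C(C)C)/C(C)=C\COCc1ccc(OC)cc1 | intermediate
15 | bis-TBS ether of 14 (3S,4Z,1′S) | CC(C)(C)[Si](C)(C)OCC(=C)[C@@H]([C@@H](O[Si](C)(C)C(C)(C)C)C=C(C)C)/C(C)=C\COCc1ccc(OC)cc1 | intermediate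
16 | (2Z,4S)-6-(TBS-oxy)-4-[(1S)-1-(TBS-oxy)-3-methylbut-2-en-1-yl]-3-methyl-5-methylidenehex-2-en-1-ol | CC(C)(C)[Si](C)(C)OCC(=C)[C@@H]([C@@H](O[Si](C)(C)C(C)(C)C)C=C(C)C)/C(C)=C\CO | intermediate
17 | ethenyl ether of 16 (allyl vinyl ether) | CC(C)(C)[Si](C)(C)OCC(=C)[C@@H]([C@@H](O[Si](C)(C)C(C)(C)C)C=C(C)C)/C(C)=C\COC=C | intermediate
18 | (3S,4S,5S)-5-(TBS-oxy)-4-[3-(TBS-oxy)prop-1-en-2-yl]-3-ethenyl-3,7-dimethyloct-6-enal | C=C[C@](C)(CC=O)[C@@H](C(=C)CO[Si](C)(C)C(C)(C)C)[C@@H](O[Si](C)(C)C(C)(C)C)C=C(C)C | intermediate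
19 | (1S,2R,3R,4S,5S)-3-(TBS-oxy)-4-[3-(TBS-oxy)prop-1-en-2-yl]-5-ethenyl-5-methyl-2-(prop-1-en-2-yl)cyclohexan-1-ol | C=C[C@]1(C)C[C@H](O)[C@@H](C(=C)C)[C@H](O[Si](C)(C)C(C)(C)C)[C@@H]1C(=C)CO[Si](C)(C)C(C)(C)C | intermediate
20 | (2S,3R,4S,5S)-3-(TBS-oxy)-4-[3-(TBS-oxy)prop-1-en-2-yl]-5-ethenyl-5-methyl-2-(prop-1-en-2-yl)cyclohexan-1-one | C=C[C@]1(C)CC(=O)[C@@H](C(=C)C)[C@H](O[Si](C)(C)C(C)(C)C)[C@@H]1C(=C)CO[Si](C)(C)C(C)(C)C | intermediate
21 | (1R,2R,3R,4S,5S)-3-(TBS-oxy)-4-[3-(TBS-oxy)prop-1-en-2-yl]-5-ethenyl-5-methyl-2-(prop-1-en-2-yl)cyclohexan-1-ol | C=C[C@]1(C)C[C@@H](O)[C@@H](C(=C)C)[C@H](O[Si](C)(C)C(C)(C)C)[C@@H]1C(=C)CO[Si](C)(C)C(C)(C)C | intermediate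
22 | diphenyl phosphite | O=[PH](Oc1ccccc1)Oc1ccccc1 | starting material
23 | tert-butyl 2-bromopropanoate | CC(Br)C(=O)OC(C)(C)C | starting material
24 | tert-butyl 2-(diphenoxyphosphoryl)propanoate | CC(C(=O)OC(C)(C)C)P(=O)(Oc1ccccc1)Oc1ccccc1 | intermediate
25 | 2-oxoethyl acetate | CC(=O)OCC=O | starting material
26 | tert-butyl (2Z)-4-(acetyloxy)-2-methylbut-2-enoate | CC(=O)OC/C=C(/C)C(=O)OC(C)(C)C | intermediate
27 | (2Z)-4-(acetyloxy)-2-methylbut-2-enoic acid | CC(=O)OC/C=C(/C)C(=O)O | intermediate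
28 | (2Z)-4-(acetyloxy)-2-methylbut-2-enoic 2,4,6-trichlorobenzoic anhydride | CC(=O)OC/C=C(/C)C(=O)OC(=O)c1c(Cl)cc(Cl)cc1Cl | intermediate
29 | (1R,2R,3R,4S,5S)-3-(TBS-oxy)-4-[3-(TBS-oxy)prop-1-en-2-yl]-5-ethenyl-5-methyl-2-(prop-1-en-2-yl)cyclohexyl (2Z)-4-(acetyloxy)-2-methylbut-2-enoate | C=C[C@]1(C)C[C@@H](OC(=O)/C(C)=C\COC(C)=O)[C@@H](C(=C)C)[C@H](O[Si](C)(C)C(C)(C)C)[C@@H]1C(=C)CO[Si](C)(C)C(C)(C)C | intermediate
30 | (1R,2R,3R,4S,5S)-3-(TBS-oxy)-4-[3-(TBS-oxy)prop-1-en-2-yl]-5-ethenyl-2-(3-hydroxyprop-1-en-2-yl)-5-methylcyclohexyl (2Z)-4-(acetyloxy)-2-methylbut-2-enoate | C=C[C@]1(C)C[C@@H](OC(=O)/C(C)=C\COC(C)=O)[C@@H](C(=C)CO)[C@H](O[Si](C)(C)C(C)(C)C)[C@@H]1C(=C)CO[Si](C)(C)C(C)(C)C | intermediate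
31 | 2-[(1R,2R,3S,4S,6R)-6-{[(2Z)-4-(acetyloxy)-2-methylbut-2-enoyl]oxy}-2-(TBS-oxy)-3-[3-(TBS-oxy)prop-1-en-2-yl]-4-ethenyl-4-methylcyclohexyl]prop-2-enal | C=C[C@]1(C)C[C@@H](OC(=O)/C(C)=C\COC(C)=O)[C@@H](C(=C)C=O)[C@H](O[Si](C)(C)C(C)(C)C)[C@@H]1C(=C)CO[Si](C)(C)C(C)(C)C | intermediate
32 | 2-[(1R,2R,3S,4S,6R)-6-{[(2Z)-4-(acetyloxy)-2-methylbut-2-enoyl]oxy}-2-(TBS-oxy)-3-[3-(TBS-oxy)prop-1-en-2-yl]-4-ethenyl-4-methylcyclohexyl]prop-2-enoic acid | C=C[C@]1(C)C[C@@H](OC(=O)/C(C)=C\COC(C)=O)[C@@H](C(=C)C(=O)O)[C@H](O[Si](C)(C)C(C)(C)C)[C@@H]1C(=C)CO[Si](C)(C)C(C)(C)C | intermediate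
33 | 2-[(1S,2R,3S,4S,6R)-6-{[(2Z)-4-(acetyloxy)-2-methylbut-2-enoyl]oxy}-4-ethenyl-2-hydroxy-3-(3-hydroxyprop-1-en-2-yl)-4-methylcyclohexyl]prop-2-enoic acid | C=C[C@]1(C)C[C@@H](OC(=O)/C(C)=C\COC(C)=O)[C@@H](C(=C)C(=O)O)[C@H](O)[C@@H]1C(=C)CO | target

**Count and risks**

Total step count: 18. Longest linear sequence: 15 steps (steps 1–11 and 15–18); steps 12–14 make the side-chain acid.

Steps most likely to fail:

Step 9. The face selectivity of the [3,3] shift at C10 may erode if the two branches on C5 do not differ enough in effective size, and the aldehyde may close onto the 1,1-disubstituted C3=C4 alkene. Fallback (temporary ring), setting out from 13: pyridinium p-toluenesulfonate (cat.) in toluene at 40 °C closes the cis-disubstituted α-methylene-γ-butyrolactone (4S,5S)-4-{(2Z)-4-[(4-methoxybenzyl)oxy]but-2-en-2-yl}-3-methylidene-5-(2-methylprop-1-en-1-yl)oxolan-2-one F1. The quinone of step 7 removes the PMB group to give lactone alcohol F2, and transfer vinylation as in step 8 gives allyl vinyl ether F3. In F3 the lactone holds the C6 alkenyl group cis and nearly eclipsed to the C1=C10 alkene, so that face is blocked, and C3=C4 has become an electron-poor acrylate that cannot compete in the ene step. The heat/Me2AlCl sequence of step 9 should then give bicyclic lactone alcohol F4. Et3SiOTf/2,6-lutidine gives its C8 triethylsilyl ether F5, i-Bu2AlH opens the lactone to diol F6, t-BuMe2SiOTf/2,6-lutidine gives bis-TBS ether F7, and pyridinium p-toluenesulfonate in MeOH removes the secondary triethylsilyl group, which comes back to the route at 19.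

Step 4. The ester-bearing, γ-branched boronate may react slowly and with incomplete enantio-induction under phosphoric acid catalysis. Fallback (resolution through covalent diastereomers), setting out from 10 and 11: Sc(OTf)3 (10 mol %) in toluene at rt gives the racemic syn adduct, that is 13 together with its enantiomer ethyl (3R,4Z)-3-[(1R)-1-hydroxy-3-methylbut-2-en-1-yl]-6-[(4-methoxybenzyl)oxy]-4-methyl-2-methylidenehex-4-enoate F8. Esterification with (2S)-2-methoxy-2-phenylacetic acid (N,N′-dicyclohexylcarbodiimide, 4-(dimethylamino)pyridine) gives the (S)-O-methylmandelate of 13 F9 and the diastereomeric (S)-O-methylmandelate of the enantiomer F10, which are separated by chromatography. i-Bu2AlH as in step 5 reduces both ester groups of F9 and comes back to the route at 14.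

Step 16. The selenium-dioxide ene oxidation may also attack the C3=C4 alkene toward C15 or over-oxidise C12. Fallback (electrophilic ene-chlorination, then exchange of chlorine for oxygen), setting out from 29: NaOCl with CeCl3·7H2O in CH2Cl2/H2O at 0 °C should convert the C11 isopropenyl group into the allylic chloride (1R,2R,3R,4S,5S)-3-(TBS-oxy)-4-[3-(TBS-oxy)prop-1-en-2-yl]-2-(3-chloroprop-1-en-2-yl)-5-ethenyl-5-methylcyclohexyl (2Z)-4-(acetyloxy)-2-methylbut-2-enoate F11. Kornblum-type oxidation with N-methylmorpholine N-oxide in MeCN gives aldehyde 31, where the fallback comes back to the route; the chlorite stage of step 17 then takes 31 to 32.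

**Further compounds**

F1 | step 9 | (4S,5S)-4-{(2Z)-4-[(4-methoxybenzyl)oxy]but-2-en-2-yl}-3-methylidene-5-(2-methylprop-1-en-1-yl)oxolan-2-one | O=C1O[C@@H](C=C(C)C)[C@@H](/C(C)=C\COCc2ccc(OC)cc2)C1=C
F2 | step 9 | (4S,5S)-4-[(2Z)-4-hydroxybut-2-en-2-yl]-3-methylidene-5-(2-methylprop-1-en-1-yl)oxolan-2-one | O=C1O[C@@H](C=C(C)C)[C@@H](/C(C)=C\CO)C1=C
F3 | step 9 | (4S,5S)-4-[(2Z)-4-(ethenyloxy)but-2-en-2-yl]-3-methylidene-5-(2-methylprop-1-en-1-yl)oxolan-2-one | O=C1O[C@@H](C=C(C)C)[C@@H](/C(C)=C\COC=C)C1=C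
F4 | step 9 | bicyclic lactone alcohol (19 with C15 as carbonyl lactonised onto O6 in place of the two TBS ethers) | C=C[C@]1(C)C[C@H](O)[C@@H](C(=C)C)[C@@H]2OC(=O)C(=C)[C@@H]21
F5 | step 9 | C8 triethylsilyl ether of F4 | C=C[C@]1(C)C[C@H](O[Si](CC)(CC)CC)[C@@H](C(=C)C)[C@@H]2OC(=O)C(=C)[C@@H]21
F6 | step 9 | C6,C15-diol from F5 (C8 triethylsilyl ether) | C=C[C@]1(C)C[C@H](O[Si](CC)(CC)CC)[C@@H](C(=C)C)[C@H](O)[C@@H]1C(=C)CO
F7 | step 9 | bis-TBS ether of F6 (C8 triethylsilyl ether of 19) | C=C[C@]1(C)C[C@H](O[Si](CC)(CC)CC)[C@@H](C(=C)C)[C@H](O[Si](C)(C)C(C)(C)C)[C@@H]1C(=C)CO[Si](C)(C)C(C)(C)C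
F8 | step 4 | ethyl (3R,4Z)-3-[(1R)-1-hydroxy-3-methylbut-2-en-1-yl]-6-[(4-methoxybenzyl)oxy]-4-methyl-2-methylidenehex-4-enoate (enantiomer of 13) | CCOC(=O)C(=C)[C@H]([C@H](O)C=C(C)C)/C(C)=C\COCc1ccc(OC)cc1
F9 | step 4 | (2S)-2-methoxy-2-phenylacetate of 13 | CCOC(=O)C(=C)[C@@H]([C@@H](OC(=O)[C@@H](OC)c1ccccc1)C=C(C)C)/C(C)=C\COCc1ccc(OC)cc1
F10 | step 4 | (2S)-2-methoxy-2-phenylacetate of F8 | CCOC(=O)C(=C)[C@H]([C@H](OC(=O)[C@@H](OC)c1ccccc1)C=C(C)C)/C(C)=C\COCc1ccc(OC)cc1
F11 | step 16 | (1R,2R,3R,4S,5S)-3-(TBS-oxy)-4-[3-(TBS-oxy)prop-1-en-2-yl]-2-(3-chloroprop-1-en-2-yl)-5-ethenyl-5-methylcyclohexyl (2Z)-4-(acetyloxy)-2-methylbut-2-enoate | C=C[C@]1(C)C[C@@H](OC(=O)/C(C)=C\COC(C)=O)[C@@H](C(=C)CCl)[C@H](O[Si](C)(C)C(C)(C)C)[C@@H]1C(=C)CO[Si](C)(C)C(C)(C)C
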